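## Retrosynthetic overview

1. The oxirane is the only ring. It is closed second to last by reagent-controlled epoxidation of the C3=C4 alkene of a (1Z,3E)-1-bromo-2-chlorodiene, and silyl removal ends the route.
2. The (Z)-BrCH=C(Cl) end comes from anti hydrochlorination of a 1-bromoenyne. The enyne is made from an (E)-2-methylenal (dibromoolefination, then E2), and the enal from cross-metathesis of a homoallylic silyl ether with methacrolein.
3. Key disconnection C5–C6: asymmetric allylboration of (R)-2-bromo-3-chloro-2-methylpropanal joins the C6–C8 fragment to the allyl fragment and sets C6.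
4. The aldehyde carries the C7 stereocentre. It comes from glycol cleavage of a bromodiol, formed by invertive bromide opening at the tertiary carbon of the Sharpless epoxide of (E)-4-chloro-3-methylbut-2-en-1-ol, which is made from prenyl acetate.

Assumption: locants C1–C8 follow the chain BrC1H=C2(Cl)–C3(CH3)–C4H–C5H2–C6H(OH)–C7(Br)(CH3)–C8H2Cl, in which the target is (1Z,3R,4S,6R,7R). The L-fructose-derived Shi ketone (made from L-sorbose) is taken as an available catalyst.

## Route

Step 1
Reactants: 1 prenyl acetate (3-methylbut-2-en-1-yl acetate)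
Product: 2 (2E)-4-hydroxy-3-methylbut-2-en-1-yl acetate
Conditions: SeO2 (0.1 equiv), t-BuOOH (2.5 equiv), CH2Cl2, rt
Reagents that add atoms: tert-butyl hydroperoxide, CC(C)(C)OO
Why: The catalytic Riley allylic oxidation runs by an ene reaction followed by a [2,3]-sigmatropic shift, which on a trisubstituted alkene hydroxylates only the methyl group trans to the chain and so fixes the E geometry on which the C7 configuration later depends.

Step 2
Reactants: 2 (2E)-4-hydroxy-3-methylbut-2-en-1-yl acetate
Product: 3 (2E)-4-chloro-3-methylbut-2-en-1-yl acetate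
Conditions: PPh3 (1.3 equiv), CCl4, reflux
Reagents that add atoms: carbon tetrachloride, ClC(Cl)(Cl)Cl
Why: In the Appel chlorination chloride displaces the oxyphosphonium group by SN2 at the primary allylic carbon, so C8–Cl is installed without allylic transposition or loss of geometry and before any bromine is present.

Step 3
Reactants: 3 (2E)-4-chloro-3-methylbut-2-en-1-yl acetate
Product: 4 (2E)-4-chloro-3-methylbut-2-en-1-ol
Conditions: iBu2AlH (2.2 equiv), CH2Cl2, −78 °C
Reagents that add atoms: none
Why: Reductive ester cleavage at −78 °C frees the alcohol without any nucleophilic alkoxide in solution, so the allylic chloride is not substituted.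

Step 4
Reactants: 4 (2E)-4-chloro-3-methylbut-2-en-1-ol
Product: 5 [(2R,3S)-3-(chloromethyl)-3-methyloxiran-2-yl]methanol
Conditions: Ti(OiPr)4 (0.1 equiv), D-(−)-diethyl tartrate (0.13 equiv), t-BuOOH (2 equiv, anhydrous), 4 Å molecular sieves, CH2Cl2, −20 °C
Reagents that add atoms: tert-butyl hydroperoxide, CC(C)(C)OO
Why: In the Sharpless asymmetric epoxidation the titanium D-(−)-tartrate complex delivers oxygen suprafacially to the face opposite to that used in the geraniol with L-(+)-tartrate case, which on this E alkene gives the (2R,3S)-epoxide with CH2OH and CH2Cl trans in about 90% ee or better.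

Step 5
Reactants: 5 [(2R,3S)-3-(chloromethyl)-3-methyloxiran-2-yl]methanol
Product: 6 (2R,3R)-3-bromo-4-chloro-3-methylbutane-1,2-diol
Conditions: Ti(OiPr)2Br2 (1.5 equiv), CH2Cl2, −20 → 0 °C; aqueous tartaric acid
Reagents that add atoms: dibromotitanium diisopropoxide, CC(C)O[Ti](Br)(Br)OC(C)C
Why: In this titanium-assisted opening of a 2,3-epoxy alcohol, chelation by tetravalent titanium weakens the C3–O bond, C3 is the tertiary carbon and C2 is deactivated by the neighbouring C–O, so bromide enters at C3 from the rear with inversion and sets the (R)-C–Br centre (C7), while any C2-opened 1,3-diol is inert in step 6.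

Step 6
Reactants: 6 (2R,3R)-3-bromo-4-chloro-3-methylbutane-1,2-diol
Product: 7 (2R)-2-bromo-3-chloro-2-methylpropanal
Conditions: NaIO4 on silica gel, CH2Cl2, rt; filtered, dried and used as a solution
Reagents that add atoms: none
Why: The Malaprade glycol cleavage removes C1 and the now superfluous carbinol centre under neutral conditions, and the resulting aldehyde has no α-hydrogen, so the bromine-bearing centre can neither epimerise nor lose chloride by E1cB.

Step 7
Reactants: 7 (2R)-2-bromo-3-chloro-2-methylpropanal; 8 allylmagnesium bromide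
Product: 11 (2R,3R)-2-bromo-1-chloro-2-methylhex-5-en-3-ol, via allylborane 9 (not isolated), via borinate 10 (not isolated)
Conditions: (+)-Ipc2BOMe ((−)-α-pinene series, 1.3 equiv) and 8 (1.25 equiv), Et2O, 0 °C → rt; then 7, −78 °C; then MeOH, pH 7 phosphate buffer, 30% H2O2, 0 °C
Reagents that add atoms: none
Why: In the Brown asymmetric carbonyl allylation the allylborane reacts through a closed Zimmerman–Traxler chair in which the isopinocampheyl groups of the (−)-α-pinene series expose the aldehyde face that gives the (3R)-carbinol (C6) over the small Felkin bias of the quaternary α-carbon, the neutral peroxide work-up keeps the new bromohydrin from closing to an epoxide, and the minor diastereomers (including the one from the minor enantiomer of 7) are removed on silica gel.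

Step 8
Reactants: 11 (2R,3R)-2-bromo-1-chloro-2-methylhex-5-en-3-ol
Product: 12 {[(2R,3R)-2-bromo-1-chloro-2-methylhex-5-en-3-yl]oxy}triethylsilane
Conditions: Et3SiOTf (1.3 equiv), 2,6-lutidine (2 equiv), CH2Cl2, −78 → 0 °C
Reagents that add atoms: triethylsilyl triflate, CC[Si](CC)(CC)OS(=O)(=O)C(F)(F)F
Why: Silylation with the triflate and a hindered, weakly basic pyridine protects the crowded alcohol without forming an alkoxide, which blocks bromohydrin closure in all later basic steps.

Step 9
Reactants: 12 {[(2R,3R)-2-bromo-1-chloro-2-methylhex-5-en-3-yl]oxy}triethylsilane; 13 methacrolein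
Product: 14 (2E,5R,6R)-6-bromo-7-chloro-2,6-dimethyl-5-(triethylsilyloxy)hept-2-enal
Conditions: 13 (8 equiv), second-generation Hoveyda–Grubbs catalyst RuCl2(H2IMes)(=CH-C6H4-2-OiPr) (5 mol %), CH2Cl2, 40 °C
Reagents that add atoms: none
Why: Olefin cross-metathesis between a terminal alkene and the electron-poor 1,1-disubstituted methacrolein is selective for the cross product and gives the thermodynamically preferred (E)-trisubstituted enal, while alkyl halides and the silyl ether are inert to the ruthenium carbene.

Step 10
Reactants: 14 (2E,5R,6R)-6-bromo-7-chloro-2,6-dimethyl-5-(triethylsilyloxy)hept-2-enal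
Product: 15 (3E,6R,7R)-1,1,7-tribromo-8-chloro-3,7-dimethyl-6-(triethylsilyloxy)octa-1,3-diene
Conditions: CBr4 (2 equiv), PPh3 (4 equiv), CH2Cl2, 0 °C
Reagents that add atoms: carbon tetrabromide, BrC(Br)(Br)Br
Why: The Ramirez dibromoolefination (first half of the Corey–Fuchs sequence) is a Wittig reaction of Ph3P=CBr2 that adds C1 under neutral conditions and leaves the E alkene, the alkyl halides and both stereocentres untouched.

Step 11
Reactants: 15 (3E,6R,7R)-1,1,7-tribromo-8-chloro-3,7-dimethyl-6-(triethylsilyloxy)octa-1,3-diene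
Product: 16 (3E,6R,7R)-1,7-dibromo-8-chloro-3,7-dimethyl-6-(triethylsilyloxy)oct-3-en-1-yne
Conditions: NaN(SiMe3)2 (1.15 equiv), THF, −78 °C, short reaction time
Reagents that add atoms: none
Why: E2 anti elimination of HBr from the 1,1-dibromoalkene by a hindered amide base stops at the 1-bromoalkyne because no alkyllithium is present, and at −78 °C the acidic vinylic hydrogen reacts much faster than the tertiary alkyl bromide.

Step 12
Reactants: 16 (3E,6R,7R)-1,7-dibromo-8-chloro-3,7-dimethyl-6-(triethylsilyloxy)oct-3-en-1-yne
Product: 17 (1Z,3E,6R,7R)-1,7-dibromo-2,8-dichloro-3,7-dimethyl-6-(triethylsilyloxy)octa-1,3-diene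
Conditions: LiCl (4 equiv), Pd(OAc)2 (5 mol %), AcOH, rt
Reagents that add atoms: lithium chloride, [Li+].[Cl-]
Why: In this palladium-catalysed hydrochlorination of a 1-haloalkyne, chloride attacks the alkyne bound to divalent palladium from the far side at C2, remote from bromine, and protonolysis of the C1–Pd bond with retention puts H trans to Cl, which makes Cl and Br cis (1Z) with the carbon chain trans to Br.

Step 13
Reactants: 17 (1Z,3E,6R,7R)-1,7-dibromo-2,8-dichloro-3,7-dimethyl-6-(triethylsilyloxy)octa-1,3-diene
Product: 18 {[(2R,3R)-3-bromo-1-{(2S,3R)-3-[(Z)-2-bromo-1-chloroethenyl]-3-methyloxiran-2-yl}-4-chloro-3-methylbutan-2-yl]oxy}triethylsilane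
Conditions: L-fructose-derived Shi ketone (1,2:4,5-di-O-isopropylidene-β-L-erythro-2,3-hexodiulo-2,6-pyranose, 0.3 equiv), 2KHSO5·KHSO4·K2SO4 (1.5 equiv), K2CO3 (5.8 equiv), Bu4NHSO4 (cat), MeCN–CH2(OMe)2, aqueous Na2B4O7 buffer, 0 °C
Reagents that add atoms: potassium peroxymonosulfate, [K+].[O-]S(=O)(=O)OO
Why: In the Shi asymmetric epoxidation the electrophilic chiral dioxirane attacks only the trisubstituted C3=C4 alkene and not the dihaloalkene, adds oxygen suprafacially through the spiro transition state so that C5 and the vinyl group stay trans, and in the L-fructose series uses the face opposite to that of the D-fructose ketone (which gives R,R-epoxides from E-trisubstituted alkenes), which sets C4 as S and C3 as R (descriptor changed by the chlorine on C2), while the silyl ether keeps the bromohydrin closed off at pH 10.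

Step 14
Reactants: 18 {[(2R,3R)-3-bromo-1-{(2S,3R)-3-[(Z)-2-bromo-1-chloroethenyl]-3-methyloxiran-2-yl}-4-chloro-3-methylbutan-2-yl]oxy}triethylsilane
Product: 19 (2R,3R)-3-bromo-1-{(2S,3R)-3-[(Z)-2-bromo-1-chloroethenyl]-3-methyloxiran-2-yl}-4-chloro-3-methylbutan-2-ol (target)
Conditions: HF·pyridine, excess pyridine, THF, 0 °C
Reagents that add atoms: none
Why: Fluoride-driven desilylation in a pyridine-buffered medium never produces a free alkoxide, so the bromohydrin does not close, and it is too weakly acidic to open the oxirane, whose cationic opening is further disfavoured by the dihalovinyl group.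

## Compound list

1 | prenyl acetate (3-methylbut-2-en-1-yl acetate) | CC(C)=CCOC(C)=O | starting material
2 | (2E)-4-hydroxy-3-methylbut-2-en-1-yl acetate | CC(=O)OC/C=C(\C)CO | intermediate
3 | (2E)-4-chloro-3-methylbut-2-en-1-yl acetate | CC(=O)OC/C=C(\C)CCl | intermediate
4 | (2E)-4-chloro-3-methylbut-2-en-1-ol | OC/C=C(\C)CCl | intermediate
5 | [(2R,3S)-3-(chloromethyl)-3-methyloxiran-2-yl]methanol | OC[C@H]1O[C@]1(C)CCl | intermediate
6 | (2R,3R)-3-bromo-4-chloro-3-methylbutane-1,2-diol | OC[C@@H](O)[C@@](C)(Br)CCl | intermediate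
7 | (2R)-2-bromo-3-chloro-2-methylpropanal | O=C[C@@](C)(Br)CCl | intermediate
8 | allylmagnesium bromide | C=CC[Mg]Br | starting material
9 | B-allyldiisopinocampheylborane of the (−)-α-pinene series | C=CCB([C@H]1C[C@H]2C[C@@H]([C@@H]1C)C2(C)C)[C@H]1C[C@H]2C[C@@H]([C@@H]1C)C2(C)C | intermediate
10 | (2R,3R)-2-bromo-1-chloro-2-methylhex-5-en-3-yl diisopinocampheylborinate | C[C@](Br)(CCl)[C@H](OB([C@H]1C[C@H]2C[C@@H]([C@@H]1C)C2(C)C)[C@H]1C[C@H]2C[C@@H]([C@@H]1C)C2(C)C)CC=C | intermediate
11 | (2R,3R)-2-bromo-1-chloro-2-methylhex-5-en-3-ol | C[C@](Br)(CCl)[C@H](O)CC=C | intermediate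
12 | {[(2R,3R)-2-bromo-1-chloro-2-methylhex-5-en-3-yl]oxy}triethylsilane | C[C@](Br)(CCl)[C@H](O[Si](CC)(CC)CC)CC=C | intermediate
13 | methacrolein (2-methylprop-2-enal) | CC(=C)C=O | starting material
14 | (2E,5R,6R)-6-bromo-7-chloro-2,6-dimethyl-5-(triethylsilyloxy)hept-2-enal | C[C@](Br)(CCl)[C@H](O[Si](CC)(CC)CC)C/C=C(\C)C=O | intermediate
15 | (3E,6R,7R)-1,1,7-tribromo-8-chloro-3,7-dimethyl-6-(triethylsilyloxy)octa-1,3-diene | C[C@](Br)(CCl)[C@H](O[Si](CC)(CC)CC)C/C=C(\C)C=C(Br)Br | intermediate
16 | (3E,6R,7R)-1,7-dibromo-8-chloro-3,7-dimethyl-6-(triethylsilyloxy)oct-3-en-1-yne | C[C@](Br)(CCl)[C@H](O[Si](CC)(CC)CC)C/C=C(\C)C#CBr | intermediate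
17 | (1Z,3E,6R,7R)-1,7-dibromo-2,8-dichloro-3,7-dimethyl-6-(triethylsilyloxy)octa-1,3-diene | C[C@](Br)(CCl)[C@H](O[Si](CC)(CC)CC)C/C=C(\C)/C(Cl)=C/Br | intermediate
18 | triethylsilyl ether of the target, (1Z,3R,4S,6R,7R) | C[C@](Br)(CCl)[C@H](O[Si](CC)(CC)CC)C[C@@H]1O[C@@]1(C)/C(Cl)=C/Br | intermediate
19 | (2R,3R)-3-bromo-1-{(2S,3R)-3-[(Z)-2-bromo-1-chloroethenyl]-3-methyloxiran-2-yl}-4-chloro-3-methylbutan-2-ol | C[C@](Br)(CCl)[C@H](O)C[C@@H]1O[C@@]1(C)/C(Cl)=C/Br | target

## Step count and risks

Total step count: 14. Longest linear sequence: 14 steps (1 → 19).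

**Step 5 (bromide opening at the tertiary carbon).**
- Risk: the chloromethyl group lowers the cation-stabilising power of C3, so attack at C2, partial loss of stereospecificity or rearrangement are possible.
- Fallback: C7 is no longer made by epoxide opening. It is carried as a racemate and sorted out after the key step. The fallback sets out from 13. HCl gas adds in conjugate fashion (Et2O, −10 °C) to give racemic 3-chloro-2-methylpropanal F1. The only α-hydrogen of F1 is replaced through the enol with Br2 (CH2Cl2, 0 °C) to give racemic 2-bromo-3-chloro-2-methylpropanal F2. Allylboration of F2 with 9, made from 8 exactly as in step 7, runs under reagent control through 10 and the C2-epimeric borinate F3. After the same buffered peroxide work-up it gives about equal amounts of 11 and (2S,3R)-2-bromo-1-chloro-2-methylhex-5-en-3-ol F4. These two are diastereomers and are separated on silica gel. The route is rejoined at 11.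

**Step 11 (strong base next to a tertiary bromide).**
- Risk: E2 loss of HBr or HCl from the C6–C8 part can compete with the vinylic elimination.
- Fallback: the alkyne is made by one-carbon homologation and brominated electrophilically, so that 15 and the amide-base elimination are avoided. The fallback sets out from 14. Me3SiC(Li)N2 (from Me3SiCHN2 and LiN(iPr)2, THF, −78 → 0 °C) adds to the aldehyde, and Colvin rearrangement gives (3E,6R,7R)-7-bromo-8-chloro-3,7-dimethyl-6-(triethylsilyloxy)oct-3-en-1-yne F5. Its terminal C–H is then brominated with N-bromosuccinimide and AgNO3 (10 mol %) in acetone at rt. The route is rejoined at 16.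

**Step 13 (asymmetric epoxidation of a halogen-deactivated, twisted diene).**
- Risk: conversion or facial selectivity may be poor, and the unnatural ketone is costly.
- Fallback: reagent control is replaced by substrate direction, which also removes the final deprotection on the epoxide. The fallback sets out from 17. HF·pyridine with excess pyridine (THF, 0 °C) gives (1Z,3E,6R,7R)-1,7-dibromo-2,8-dichloro-3,7-dimethylocta-1,3-dien-6-ol F6. VO(acac)2 (5 mol %) and t-BuOOH (toluene, 0 °C) then epoxidise the homoallylic alcohol through a chair-like vanadate ester. In this transition state the bulky C7 group sits equatorial, and oxygen goes to the C3=C4 face that makes the C4–O and C6–O bonds syn, as in the target. The minor diastereomer is removed by chromatography. The route is rejoined at 19. F6 is also what step 12 would deliver if acetic acid removed the silyl group, so this path covers that case as well.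

Further compounds
F1 | step 5 | 3-chloro-2-methylpropanal (racemic) | CC(CCl)C=O
F2 | step 5 | 2-bromo-3-chloro-2-methylpropanal (racemic) | CC(Br)(CCl)C=O
F3 | step 5 | (2S,3R)-2-bromo-1-chloro-2-methylhex-5-en-3-yl diisopinocampheylborinate | C[C@@](Br)(CCl)[C@H](OB([C@H]1C[C@H]2C[C@@H]([C@@H]1C)C2(C)C)[C@H]1C[C@H]2C[C@@H]([C@@H]1C)C2(C)C)CC=C
F4 | step 5 | (2S,3R)-2-bromo-1-chloro-2-methylhex-5-en-3-ol | C[C@@](Br)(CCl)[C@H](O)CC=C
F5 | step 11 | (3E,6R,7R)-7-bromo-8-chloro-3,7-dimethyl-6-(triethylsilyloxy)oct-3-en-1-yne | C[C@](Br)(CCl)[C@H](O[Si](CC)(CC)CC)C/C=C(\C)C#C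
F6 | step 13 | (1Z,3E,6R,7R)-1,7-dibromo-2,8-dichloro-3,7-dimethylocta-1,3-dien-6-ol | C[C@](Br)(CCl)[C@H](O)C/C=C(\C)/C(Cl)=C/Br
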